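Target is not safe once made.

    partner + intermediate → target (k1 = 0.022 L mol⁻¹ min⁻¹)
    substrate → intermediate (k2 = 0.0012 min⁻¹)
    partner → decomposed reagent (k3 = 5.6 × 10⁻⁴ min⁻¹)
    substrate + target → side product (k4 = 0.039 L mol⁻¹ min⁻¹)
    substrate ⇌ dormant form (K5 = 1.9, k5 = 6.9 × 10⁻⁴ min⁻¹)

in all of them: time 10 d

| flask | substrate | partner | remark |
|---|---|---|---|
| autumn | 0.050 M (fed, over 8.0 d) | 1.50 equiv | all else is in the flask from the start; the feed brings no volume worth counting |
| midnight | 0.050 M (in portions, 3, over 8.0 d) | 1.50 equiv | first portion at the start, last at 8.0 d |
| dawn | 0.050 M (fed, over 20 h) | 1.50 equiv | all else is in the flask from the start; the feed brings no volume worth counting |
| summer | 0.050 M | 1.50 equiv (fed, over 8.0 d) | all else is in the flask from the start; the feed brings no volume worth counting |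
| dusk | 0.050 M | 1.50 equiv | everything together at the start |

1. the flask that comes out highest in amount of side product, in percent of the substrate charged, or "all alike" when all lie within 1.5 percentage points (autumn / midnight / dawn / summer / dusk / all alike)
2. side product at the end, in percent of the substrate charged, autumn
3. side product at the end, in percent of the substrate charged, midnight
4. side product at the end, in percent of the substrate charged, dawn
5. side product at the end, in percent of the substrate charged, summer
6. side product at the end, in percent of the substrate charged, dusk

- percent here means substrate units held: one side product counts as two
- run time (autumn): 10 d

Side product forms when substrate meets target, so we follow the fraction of target left, not the side product made. For a target molecule the side step is pseudo-first-order, its rate constant times c(substrate), so the fraction left after any stretch is the exponential of minus that constant times the area under c(substrate) against time. We can reckon this area without knowing the curve. Substrate leaves by the first-order step to intermediate, while the dormant form holds it back and returns it, so if we neglect what the side step itself takes, the charge, once fully turned over, lays down an area equal to its concentration over that step's constant, however it is fed. We therefore define the exposure number as the side step's constant times the charge over the constant of the step to intermediate, which is 1.62. Target present before any substrate has turned over keeps the fraction 19.8%, and target made later keeps more.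

How much target autumn makes is a separate reckoning. Partner has a lifetime of 1.24 d against decomposition, and the feed lasts longer, 6.45 lifetimes. A unit of substrate waits on average 1.68 d in substrate and dormant form before it becomes intermediate. We take c(intermediate) as the feed rate times the time past that wait and the fraction of partner left as the exponential of minus its decay constant times time, neglecting partner used in coupling. Integrating the coupling rate then gives target made in autumn as 11.8% of the charge. If that target met the whole exposure, the side product in autumn, counted double, would be 19.0%. This is a high estimate, since target made later meets less exposure. The integral assumes a steady substrate feed that outlasts partner's lifetime, so our reckoning stops at autumn.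

The forecast names dusk as highest, with 14% for autumn, below our figure, then 31% for midnight, 35% for dawn, 27% for summer and 38% for dusk, holding that “slow substrate feeding keeps substrate low while target is scarce”.

The simulation puts dusk highest, with side product at 15.2% in autumn, 24.8% in midnight, 32.2% in dawn, 18.2% in summer and 36.1% in dusk. Dusk stands 21 percentage points above autumn; without partner's decomposition that difference becomes −5.7 points, and without the way back from dormant form to substrate it becomes 4.4 points, each a part of one effect. Autumn ends with 34.1% of its target left, above the exposure floor. Its neighbour with 0.600 equiv of partner keeps 31.9% and ends at 7.62% side product.

Its constants were chosen freely; the run is a simulation.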